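**Late times.** Late in these flasks the gap between right-handed and left-handed substrate answers to two things: how fast it fades as the two turn into each other (racemization), and how much the dying catalyst still feeds it.

all flasks: left-handed substrate 0.10 M; right-handed substrate 0.10 M

| charge | partner | protic impurity | free catalyst | remark | time |
|---|---|---|---|---|---|
| midnight | 0.30 M | 0.010 M | 0.93 mM | run made earlier |  |
| violet | 0.200 M | 0.0100 M | 0.93 mM |  | 5.0 h |
| grey | 0.200 M | 0.0100 M | 0.50 mM |  | 5.0 h |

midnight run (percent of the left-handed substrate and right-handed substrate together charged)

| time / min | right-handed substrate / % | left-handed substrate / % |
|---|---|---|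
| 15.0 | 40.8 | 31.6 |
| 30.0 | 38.9 | 29.6 |
| 50.0 | 36.8 | 29.5 |
| 60.0 | 35.6 | 28.8 |

(standard deviation of a reading: 0.3 percentage points)

- free catalyst is single-handed; left-handed substrate and right-handed substrate are mirror images of each other, charged as a racemate, each of them at the stated concentration
- what may be going on: partner + free catalyst + left-handed substrate -> free catalyst + left-handed product; partner + free catalyst + right-handed substrate -> free catalyst + right-handed product; left-handed substrate <-> right-handed substrate; 2 free catalyst -> spent catalyst; partner + protic impurity -> quenched reagent
- an excess is the difference of the two amounts in percent of their sum
- an excess is below zero if the other one leads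
- no earlier run changes the charge of free catalyst; that part of a forecast is a guess

- which one finishes higher in excess of right-handed substrate over left-handed substrate among what is left of the two ("neither" within 2 percentage points) (violet / grey / neither)
- excess of right-handed substrate over left-handed substrate among what is left of the two at the end, violet
- excess of right-handed substrate over left-handed substrate among what is left of the two at the end, grey

**Fading rate.** In the midnight run the gap falls from 9.2 percentage points at 15.0 min to 6.8 points at 60.0 min, while 8 points of substrate reacts. Up to the first reading, 33.3 % of what reacted showed up as gap. Add that share of the later loss to the fall, divide by the mean gap and the time, and you read the fading rate, the fraction of the gap lost per minute with no feed, 0.0141 min⁻¹.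

**Two extremes.** Scale both to violet's partner. With the catalyst dead after the last reading, the excess fades to 0.240 % at 5.0 h. With the catalyst holding its late pace, feed and fading balance at 4.36 %.

**Between them.** Pairwise death makes [free catalyst] fall as one over the time, whatever the charge, once the stall is long past; that part is a guess. The pace then shrinks the balance to 0.472 %, and with the faded remainder my own figure is 0.712 % for both flasks.

**The forecast.** It gives 0.8 % for violet, 0.7 % for grey and neither; in its words, “violet and grey should nearly coincide”.

**Result.** Violet ends at 1.15 % and grey at 1.14 %, so the answer is neither.

    partner + free catalyst + left-handed substrate → free catalyst + left-handed product (k = 11.0 L² mol⁻² s⁻¹)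
    partner + free catalyst + right-handed substrate → free catalyst + right-handed product (k = 4.30 L² mol⁻² s⁻¹)
    left-handed substrate ⇌ right-handed substrate (k = 1.10 × 10⁻⁴ s⁻¹)
    2 free catalyst → spent catalyst (k = 8.60 L mol⁻¹ s⁻¹)
    partner + protic impurity → quenched reagent (k = 0.00760 L mol⁻¹ s⁻¹)

At 5.00 h, free catalyst stands at 0.00322 mM in violet and 0.00321 mM in grey, from charges of 0.93 mM and 0.50 mM. Grey read at 80 min shows 5.57 %; the fading rate as read from the midnight run, applied over the remaining time with no feed, gives an estimate of 0.250 %, and grey ends at 1.14 %.

The runs are calculated on assumed constants, and the scatter is random.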